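The cedar run's last reading, 0.0297 M at 4.8 min, stood lower than the birch run's 0.0337 M at the same time, and cedar was still climbing. My next flask, maple, kept the cedar charge and changed the time, to 14 min. What I had to judge was how far past the readings that time lay.

| setting | cedar | larch | birch | elm | maple |
|---|---|---|---|---|---|
| Z | 0.0800 M | 0.0480 M | 0.0800 M | 0.240 M | 0.0800 M |
| L | 0.0880 M | 0.0560 M | 0.130 M | 0.0880 M | 0.0880 M |
| time |  |  |  |  | 14 min |

- cedar run (time / min: [E] / M): 0.37: 0.0053; 1.1: 0.0134; 2.1: 0.0203; 3.4: 0.0265; 4.8: 0.0297
- larch run (time / min: [E] / M): 0.37: 0.0028; 1.1: 0.0069; 2.1: 0.0099; 3.4: 0.0135; 4.8: 0.0166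
- birch run (time / min: [E] / M): 0.37: 0.0074; 1.1: 0.0163; 2.1: 0.0260; 3.4: 0.0335; 4.8: 0.0337
- elm run (time / min: [E] / M): 0.37: 0.0156; 1.1: 0.0360; 2.1: 0.0532; 3.4: 0.0564; 4.8: 0.0562

(standard deviation of a reading: 8 × 10⁻⁴ M)

1. apparent order in [Z] of the starting rate, round the charge of the cedar run (the rate where two percent of its Z have turned into E) (one fixed amount of E, the same in the runs compared)
2. apparent order in [L] of the starting rate, round the charge of the cedar run (the rate where two percent of its Z have turned into E)
3. E in the maple run at 14 min, as a share of the Z charged

- Overall: Z + L -> E.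
- Constant volume, constant temperature.
- What is held in complexes is read along with the free species.
- An order is taken over about fifteen percent of the charge, up and down.

I counted in turnovers. The first cedar reading gives a starting rate near 0.0143 M min⁻¹, and Z, at 0.0800 M against 0.0880 M of L, is the limiting reagent by charge. Dividing that charge by the rate gives 5.58 min. This is the turnover time, the minutes the limiting charge would last at the starting rate. Cedar's readings end at 0.860 turnover times, and maple's 14 min is 2.51.

In the elm run the smaller charge is the 0.0880 M of L, and the first reading gives a starting rate near 0.0422 M min⁻¹, so its turnover time is shorter, 2.09 min. Its last reading thus stands at 2.30 turnover times, just short of maple's count, and it reads flat: 0.0564 M, then 0.0562 M, a difference smaller than the scatter. But that flat stretch covers 1.40 min of clock time, and maple's wait beyond cedar's last reading is 9.20 min. So I left the recipe alone and kept the long time.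

The forecast gave orders of 0.95 in Z (0.75 to 1.15) and 0.55 in L (0.3 to 0.85), and 40% of the Z charged (37% to 45%), since cedar “should level off slightly below birch”.

Maple gives 26.5% of the Z charged, or 0.0212 M of E, less than cedar's last reading; the apparent orders are 1.0 in Z and 0.61 in L.

    Z + L → E + Q (7.380 M⁻¹ min⁻¹)
    2 L ⇌ L2, settled at all times (46.50 M⁻¹)
    E → Vo (0.1266 min⁻¹)

E is lost to Vo with a lifetime of 7.90 min, and maple's 14 min spans 1.77 lifetimes. Maple's turnover time, the 5.58 min reckoned from cedar's first reading on the same charge, is 0.706 of that lifetime. Elm's, 2.09 min, is 0.265 of it, and elm's last reading of E stood at 63.9% of its L charge.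

The readings were computed with made-up constants; scatter was added.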